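**Numbering.** Quinoline numbering is used for the bicycle (ring A = N1, C2, C3, C4, C4a, C8a; ring B = C4a, C5, C6, C7, C8, C8a) and C1'–C8' for the chain on C5.

## The problem

Compound 27 is a cis-fused decahydroquinoline with a methyl group on C2, an (E)-oct-2-enoyl group on O3 and a 5-hydroxyoctyl chain on C5. Five ring stereocentres (2R, 3S, 4aR, 5R, 8aS) must be set relative to one another: CH3 and O3 are trans, H2 and H8a are cis, the ring fusion is cis, and on ring B the substituents C4 (on C4a), N1 (on C8a) and C1' (on C5) all lie on one face. C2 can be bought in the D-alanine series, C3 can be controlled from C2 in an open chain, and C2 and C3 together can control C4a and C8a if ring A closes through a chair in which both are equatorial. C5 is the hard centre: its chain sits on the concave face, cis to C4, where conjugate addition from outside would not place it. The sixth centre, C5' (R), is four methylene groups away from the ring, cannot be induced, and must come from an enantiopure building block. The enoate is the fragile group (reducible, a Michael acceptor, cleaved by hydride and base), and the secondary amine would compete for any acylating agent. The ester therefore goes on late, onto an N-protected alcohol, and only a non-reductive acidic unmasking may follow it. The enabling feature is that N1 and C1' are 1,3-cis on ring B and can both be axial, so N1 can hold C1' on a two-atom tether whose carbonyl carbon becomes C2'. This is a six-membered lactam (N1, C2', C1', C5, C4a, C8a) bridging ring B.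

## Retrosynthesis

**27 to 23 and 24.** The O3–acyl bond is cut, together with the N–Boc and O–Si bonds of the protected ester 26. Acylating last keeps the enoate away from hydrogenation, hydride and ylide chemistry; any earlier acylation would expose it to one of them. This removes eight carbons and the Michael acceptor. The forward reaction must acylate O3 only, so N1 is a carbamate and O5' a silyl ether in alcohol 23, and both come off with acid from 26. The acid partner is (E)-oct-2-enoic acid 24.

**23 to 17 and 19.** Alcohol 23 comes from silyl ether 22 by one hydrogenation that saturates C2'=C3' and removes the benzyl group from O3. Ether 22 comes from alkenol 21, and the C2'=C3' bond of 21 is cut to aldehyde 17 and phosphonium salt 19. This cut is preferred over C1'–C2' or C4'–C5' because C2' is the carbonyl carbon that the tether leaves behind, and because it places C5' in a C3'–C8' piece that needs no asymmetric step. Salt 19 is the adduct of a one-carbon ylide with (R)-1,2-epoxypentane 18. The chain shrinks to a two-carbon aldehyde. Alkene geometry does not matter; the free hydroxyl of 19 is carried as the alkoxide and silylated afterwards so that O5' and O3 stay distinguishable.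

**17 to 14.** Aldehyde 17 is traced through N-Boc alcohol 16 and amino alcohol 15 back to lactam 14 by re-forming the N1–C2' amide bond. This reveals the bridged 2-azabicyclo[3.3.1]nonan-3-one. The forward step needs a reductive cleavage of a tertiary lactam at C–N, not C–O.

**14 to 13 (key disconnection).** The C5–C1' bond is cut to give iodoacetamide 13, which carries only a C5=C6 double bond in ring B. The neighbouring options, adding C1' intermolecularly to an sp2 C5, would deliver it to the convex face; the tether reverses this. One ring and the C5 stereocentre disappear. The forward radical closure must be 6-exo and must outrun reduction of the radical.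

**13 to 9.** The N–acyl bond is cut to amine 11 and iodoacetyl chloride 12, then N1–C8a is cut to open-chain amine 9. This gives a cyclohexa-2,5-dienyl group whose two double bonds are diastereotopic: one forms C8a–N, and the other is left as the C5=C6 bond the key step needs. Cutting N1–C2 instead would discard the alanine stereocentre. The forward 6-exo aminomercuration must select one alkene and give a cis fusion.

**9 to 4 and 5.** Amine 9 comes from carbamate 8 and alcohol 7. The C4–C4a bond of 7 is cut to epoxide 4 and cyclohexa-1,4-diene 5. This is the only carbon–carbon bond needed between two simple pieces, and 5 is symmetric. The dienyl anion must react at its central carbon and at the CH2 of the epoxide.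

**4 to 1.** Epoxide 4 comes from chloroketone 2, which comes from the commercial N-methoxy-N-methylamide 1 of N-Boc-D-alanine by one-carbon homologation (that carbon becomes C4). The forward reduction must set C3 anti to the nitrogen on C2.

## Roads not taken

**Alternative 1:** Intramolecular Diels–Alder reaction. The cut is C4a–C8a plus C5–C6, leading back to the open-chain N-(buta-1,3-dienyl) carbamate A1 with a (Z)-alkene that already carries the whole chain. Heating A1 would give hexahydroquinoline A2, closing rings A and B together.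
- Merits: two rings and three stereocentres (C4a, C5, C8a) in one step; convergent; the (Z)-geometry translates directly into the cis relation of C4 and C1'; no tin or mercury.
- Weak points: the cis fusion and the facial choice relative to C2 and C3 rest on transition-state preferences of a flexible tether and are not enforced. The dienophile is an unactivated dialkyl alkene, so high temperatures are needed, which an acid- and heat-sensitive dienyl carbamate may not tolerate. A1 itself needs an N-dienylation of a hindered carbamate and a Z-selective olefination.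
- Comparison: this road is more convergent and forms more bonds per step, and it is probably shorter after the cycloaddition. The chosen plan sets against it that C5 can only form on the required face, and that C4a and C8a are selected through a defined chair with both substituents equatorial.

**Alternative 2:** Cyclobutene ring-rearrangement metathesis. The cut is C3=C4, leading back to the N-(but-3-en-2-yl) carbamate A3 of a cis-bicyclo[4.2.0]oct-7-enyl amine. A second-generation Grubbs catalyst would open the cyclobutene and close ring A, giving the 5-vinyl octahydroquinoline A4.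
- Merits: catalytic; driven by ring strain; C4a, C5 and C8a are carried over stereospecifically; ring A is built in a single step.
- Weak points: A3 needs an enantiopure cyclobutene with three contiguous centres and a hindered N-alkylation with a defined secondary allylic unit. In A4 the oxygen on C3 still has to be added to the C3=C4 bond with regiocontrol (C3 over C4) and trans to the methyl group, while a more reactive vinyl group is present. The vinyl group supplies only C1' and C2', so the chain must still be grown.
- Comparison: this road makes ring A more economically than the chosen plan. The chosen plan sets against it that O3 and C2 are present in the correct oxidation state and configuration from the first step, so no late regioselective oxygenation is needed.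

**Alternative 3:** Diels–Alder reaction of levoglucosenone. The cut is C4a–C5 plus C8a–C8, leading back to levoglucosenone A5 and the (E)-diene A6 that carries the full chain. A thermal or ZnCl2-promoted cycloaddition would give the endo adduct A7.
- Merits: a cheap chiral enone with one face shielded by the anhydro bridge; ring B, its stereotriad and the complete chain (including C5') arrive in one step.
- Weak points: a 1-alkyl diene gives only modest regio- and endo-control. In A7, C8a bears carbon where nitrogen is needed, so N1 must be introduced by degradation and rearrangement; the ketone at C4 must be removed; C2 with its methyl group must be added and ring A closed. The stereocentre next to the ketone can epimerise.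
- Comparison: this road sets the carbocyclic stereotriad and attaches the chain more directly than the chosen plan. The chosen plan sets against it that every ring A atom, including N1, is in place before the bicycle forms, so no long redox and degradation endgame is needed.

Key step: step 8

**Assumption.** Alkenes 21 and 22 are carried as E/Z mixtures at C2'=C3' (SMILES written without geometry), because step 15 saturates this bond.

## Route

Step 1
Reactants: 1 tert-butyl N-[(2R)-1-[methoxy(methyl)amino]-1-oxopropan-2-yl]carbamate (commercial N-methoxy-N-methylamide of N-Boc-D-alanine)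
Product: 2 tert-butyl N-[(2R)-4-chloro-3-oxobutan-2-yl]carbamate
Conditions: ICH2Cl, MeLi·LiBr (3 equiv each), THF/Et2O, −78 °C; aq. NH4Cl
Reagents that add atoms: chloroiodomethane, ClCI
Why: Chloromethyllithium (iodine–lithium exchange) adds to the N-methoxy-N-methylamide and the chelated tetrahedral adduct survives until quench, so mono-addition gives the chloromethyl ketone (carbenoid homologation). The carbamate is N-lithiated first, which protects C2 against enolisation.

Step 2
Reactants: 2 tert-butyl N-[(2R)-4-chloro-3-oxobutan-2-yl]carbamate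
Product: 4 tert-butyl N-[(1R)-1-[(2R)-oxiran-2-yl]ethyl]carbamate, via chlorohydrin 3 (not isolated)
Conditions: LiAlH(OtBu)3, EtOH, −78 °C; then KOH, EtOH, 0 °C → rt
Reagents that add atoms: none
Why: Cyclic-model (chelation-type) hydride reduction of the carbamate-protected α-amino ketone delivers hydride past H and not past CH3 on C2, which should give the anti (2R,3R) chlorohydrin. Its alkoxide then closes the epoxide by intramolecular Williamson displacement without touching either stereocentre; any syn epoxide is removed by chromatography.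

Step 3
Reactants: 5 cyclohexa-1,4-diene; 4 tert-butyl N-[(1R)-1-[(2R)-oxiran-2-yl]ethyl]carbamate
Product: 7 tert-butyl N-[(2R,3S)-4-(cyclohexa-2,5-dien-1-yl)-3-hydroxybutan-2-yl]carbamate, via cyclohexa-2,5-dienyllithium 6 (not isolated)
Conditions: 5 (3 equiv), s-BuLi, TMEDA, THF, −78 °C; then 4, −78 → −20 °C; aq. NH4Cl
Reagents that add atoms: none
Why: Deprotonation of the doubly allylic CH2 gives the pentadienyl anion, which reacts with hard electrophiles at its central carbon and so keeps the skipped diene; it opens the epoxide by SN2 attack at the unsubstituted carbon, forming C4–C4a. The first equivalent is consumed by the carbamate N–H, and C3 is not involved (3S by priority change only).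

Step 4
Reactants: 7 tert-butyl N-[(2R,3S)-4-(cyclohexa-2,5-dien-1-yl)-3-hydroxybutan-2-yl]carbamate
Product: 8 tert-butyl N-[(2R,3S)-3-(benzyloxy)-4-(cyclohexa-2,5-dien-1-yl)butan-2-yl]carbamate
Conditions: 2-benzyloxy-1-methylpyridinium triflate, MgO, PhCF3, 85 °C
Reagents that add atoms: 2-benzyloxy-1-methylpyridinium trifluoromethanesulfonate, C[n+]1ccccc1OCc1ccccc1.[O-]S(=O)(=O)C(F)(F)F
Why: Thermal benzyl transfer from the pyridinium salt under near-neutral conditions etherifies the secondary alcohol. No alkoxide is formed, so the carbamate cannot close to an oxazolidinone and nitrogen is not benzylated.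

Step 5
Reactants: 8 tert-butyl N-[(2R,3S)-3-(benzyloxy)-4-(cyclohexa-2,5-dien-1-yl)butan-2-yl]carbamate
Product: 9 (2R,3S)-3-(benzyloxy)-4-(cyclohexa-2,5-dien-1-yl)butan-2-amine
Conditions: TFA, CH2Cl2, 0 °C; aq. NaOH
Reagents that add atoms: none
Why: Acidolysis of the tert-butyl carbamate frees the primary amine; the benzyl ether and the unconjugated diene should be stable to cold trifluoroacetic acid.

Step 6
Reactants: 9 (2R,3S)-3-(benzyloxy)-4-(cyclohexa-2,5-dien-1-yl)butan-2-amine
Product: 11 (2R,3S,4aR,8aS)-3-(benzyloxy)-2-methyl-1,2,3,4,4a,7,8,8a-octahydroquinoline, via C8 organomercurial 10 (not isolated)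
Conditions: Hg(OCOCF3)2 (1.05 equiv), THF, 0 °C → rt; then NaBH4, 3 M NaOH, 0 °C
Reagents that add atoms: none
Why: Intramolecular aminomercuration (anti addition, 6-exo) followed by hydride demercuration; nitrogen attacks the alkene carbon next to C4a on the face that carries the tether, so the fusion is cis. Of the two diastereotopic alkenes, the one chosen lets the forming piperidine chair keep CH3 on C2 and OBn on C3 equatorial, which sets 4aR,8aS; the other alkene would need both axial, with OBn 1,3-diaxial to C5. The untouched alkene becomes C5=C6.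

Step 7
Reactants: 11 (2R,3S,4aR,8aS)-3-(benzyloxy)-2-methyl-1,2,3,4,4a,7,8,8a-octahydroquinoline; 12 iodoacetyl chloride
Product: 13 1-[(2R,3S,4aR,8aS)-3-(benzyloxy)-2-methyl-3,4,4a,7,8,8a-hexahydroquinolin-1(2H)-yl]-2-iodoethan-1-one
Conditions: aq. NaHCO3, CH2Cl2, 0 °C
Reagents that add atoms: none
Why: Schotten–Baumann N-acylation; the acid chloride reacts at nitrogen far faster than the C–I carbon is displaced, and the two-phase bicarbonate medium removes HCl.

Step 8
Reactants: 13 1-[(2R,3S,4aR,8aS)-3-(benzyloxy)-2-methyl-3,4,4a,7,8,8a-hexahydroquinolin-1(2H)-yl]-2-iodoethan-1-one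
Product: 14 (2R,3S,4aR,5S,8aS)-3-(benzyloxy)-2-methyloctahydro-1,5-ethanoquinolin-10-one (tricyclic lactam; N1 and C5 bridged by C2'(=O)–C1'H2, with C1' on C5 cis to N1 and C4)
Conditions: Bu3SnH (1.3 equiv, syringe pump), AIBN (cat.), PhH (0.005 M), reflux
Reagents that add atoms: none
Why: The tributyltin radical abstracts iodine from 13 to give the carbamoylmethyl radical C1', which adds to C5 of the C5=C6 bond; the C6 radical then takes hydrogen from Bu3SnH and carries the chain. The closest known reaction type is the tin-hydride cyclisation of N-(cyclohex-3-enyl) α-haloacetamides to 2-azabicyclo[3.3.1]nonan-3-ones. The lactam ring (N1, C2', C1', C5, C4a, C8a) closes in the 6-exo-trig mode. The only new stereocentre is C5, and the tether controls it: the radical hangs from N1, which is axial on ring B in the reacting conformer (the one with CH3 and OBn equatorial on ring A), so C1' can reach C5 only on the face cis to N1 and C4, through a chair–chair bicyclo[3.3.1] transition state. The step needs attack at C5 over C6; this is secured by ring size, since 7-endo closure would give a more strained bicyclo[3.2.2] bridge. It also needs cyclisation to outrun hydrogen transfer to the first radical; this is secured by a low stationary concentration of Bu3SnH, which also leaves time for amide rotation and ring inversion into the reactive conformer. The benzyl ether and the centres C2, C3, C4a and C8a are spectators.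

Step 9
Reactants: 14 tricyclic lactam
Product: 15 2-[(2R,3S,4aR,5S,8aS)-3-(benzyloxy)-2-methyldecahydroquinolin-5-yl]ethan-1-ol
Conditions: LiNH2BH3 (from BH3·NH3 and n-BuLi), THF, 0 → 40 °C; aq. HCl, then NaOH
Reagents that add atoms: none
Why: Lithium amidotrihydroborate reduces tertiary amides to primary alcohols with C–N cleavage: hydride adds to the lactam carbonyl, the hindered N1 leaves from the tetrahedral intermediate, and the aldehyde is reduced on to the C2' alcohol. No stereocentre is touched.

Step 10
Reactants: 15 2-[(2R,3S,4aR,5S,8aS)-3-(benzyloxy)-2-methyldecahydroquinolin-5-yl]ethan-1-ol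
Product: 16 tert-butyl (2R,3S,4aR,5S,8aS)-3-(benzyloxy)-5-(2-hydroxyethyl)-2-methyloctahydroquinoline-1(2H)-carboxylate
Conditions: Boc2O, Et3N, THF, 50 °C
Reagents that add atoms: di-tert-butyl dicarbonate, CC(C)(C)OC(=O)OC(=O)OC(C)(C)C
Why: Carbamoylation of the secondary amine; without an acylation catalyst the primary alcohol does not react with Boc2O.

Step 11
Reactants: 16 tert-butyl (2R,3S,4aR,5S,8aS)-3-(benzyloxy)-5-(2-hydroxyethyl)-2-methyloctahydroquinoline-1(2H)-carboxylate
Product: 17 tert-butyl (2R,3S,4aR,5S,8aS)-3-(benzyloxy)-2-methyl-5-(2-oxoethyl)octahydroquinoline-1(2H)-carboxylate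
Conditions: Dess–Martin periodinane, CH2Cl2, 0 °C → rt
Reagents that add atoms: none
Why: Dess–Martin oxidation stops at the aldehyde and tolerates the carbamate and the benzyl ether; C5 is β to the carbonyl and cannot epimerise.

Step 12
Reactants: 18 (R)-1,2-epoxypentane
Product: 19 [(3R)-3-hydroxyhexyl]triphenylphosphonium bromide
Conditions: Ph3PCH3Br, n-BuLi, THF, 0 °C; then 18, 0 °C → rt; aq. HBr
Reagents that add atoms: methyltriphenylphosphonium bromide, C[P+](c1ccccc1)(c1ccccc1)c1ccccc1.[Br-]; hydrogen bromide, Br
Why: Methylidenetriphenylphosphorane opens the terminal epoxide at CH2 (SN2), and acid quench of the betaine gives the γ-hydroxyalkylphosphonium salt. The carbinol carbon is not involved, so 5'R comes unchanged from 18.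

Step 13
Reactants: 19 [(3R)-3-hydroxyhexyl]triphenylphosphonium bromide; 17 tert-butyl (2R,3S,4aR,5S,8aS)-3-(benzyloxy)-2-methyl-5-(2-oxoethyl)octahydroquinoline-1(2H)-carboxylate
Product: 21 tert-butyl (2R,3S,4aR,5S,8aS)-3-(benzyloxy)-5-[(5R)-5-hydroxyoct-2-en-1-yl]-2-methyloctahydroquinoline-1(2H)-carboxylate (E/Z mixture), via lithium γ-oxido ylide 20 (not isolated)
Conditions: 19 (1.6 equiv), n-BuLi (2 equiv per 19), THF, −78 → 0 °C; then 17, −78 °C → rt; aq. NH4Cl
Reagents that add atoms: none
Why: Two equivalents of base give the γ-oxido ylide, which undergoes Wittig olefination with aldehyde 17 and forms C2'=C3'; the lithium alkoxide serves as its own protecting group. Alkene geometry is of no consequence.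

Step 14
Reactants: 21 tert-butyl (2R,3S,4aR,5S,8aS)-3-(benzyloxy)-5-[(5R)-5-hydroxyoct-2-en-1-yl]-2-methyloctahydroquinoline-1(2H)-carboxylate
Product: 22 tert-butyl (2R,3S,4aR,5S,8aS)-3-(benzyloxy)-5-[(5R)-5-[(tert-butyldimethylsilyl)oxy]oct-2-en-1-yl]-2-methyloctahydroquinoline-1(2H)-carboxylate (E/Z mixture)
Conditions: TBSCl, imidazole, DMF, rt
Reagents that add atoms: tert-butyldimethylsilyl chloride, CC(C)(C)[Si](C)(C)Cl
Why: Standard silylation of the unhindered secondary alcohol; it distinguishes O5' from O3, which is still a benzyl ether.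

Step 15
Reactants: 22 tert-butyl (2R,3S,4aR,5S,8aS)-3-(benzyloxy)-5-[(5R)-5-[(tert-butyldimethylsilyl)oxy]oct-2-en-1-yl]-2-methyloctahydroquinoline-1(2H)-carboxylate
Product: 23 tert-butyl (2R,3S,4aR,5R,8aS)-5-[(5R)-5-[(tert-butyldimethylsilyl)oxy]octyl]-3-hydroxy-2-methyloctahydroquinoline-1(2H)-carboxylate
Conditions: H2 (1 atm), Pd(OH)2/C, EtOAc, rt
Reagents that add atoms: none
Why: Heterogeneous hydrogenation saturates the disubstituted alkene and hydrogenolyses the benzyl ether in the same operation; the carbamate and the silyl ether are inert in ethyl acetate.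

Step 16
Reactants: 23 tert-butyl (2R,3S,4aR,5R,8aS)-5-[(5R)-5-[(tert-butyldimethylsilyl)oxy]octyl]-3-hydroxy-2-methyloctahydroquinoline-1(2H)-carboxylate; 24 (2E)-oct-2-enoic acid
Product: 26 tert-butyl (2R,3S,4aR,5R,8aS)-5-[(5R)-5-[(tert-butyldimethylsilyl)oxy]octyl]-2-methyl-3-{[(2E)-oct-2-enoyl]oxy}octahydroquinoline-1(2H)-carboxylate, via mixed anhydride 25 (not isolated)
Conditions: 24, 2,4,6-trichlorobenzoyl chloride, Et3N, THF, rt; then 23, DMAP, PhMe, rt → 40 °C
Reagents that add atoms: none
Why: Yamaguchi esterification: the mixed anhydride passes the enoyl group through the acylpyridinium to the hindered secondary alcohol O3 with the E-geometry intact. N1 (carbamate) and O5' (silyl ether) cannot compete.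

Step 17
Reactants: 26 tert-butyl (2R,3S,4aR,5R,8aS)-5-[(5R)-5-[(tert-butyldimethylsilyl)oxy]octyl]-2-methyl-3-{[(2E)-oct-2-enoyl]oxy}octahydroquinoline-1(2H)-carboxylate
Product: 27 (2R,3S,4aR,5R,8aS)-5-[(5R)-5-hydroxyoctyl]-2-methyldecahydroquinolin-3-yl (2E)-oct-2-enoate
Conditions: TFA/H2O (9:1), CH2Cl2, 0 °C → rt; aq. NaHCO3
Reagents that add atoms: none
Why: Aqueous trifluoroacetic acid cleaves the tert-butyl carbamate and the silyl ether together, while the ester and its conjugated double bond are stable to acid. No reductive or basic step follows the acylation.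

## Compound list

1 | tert-butyl N-[(2R)-1-[methoxy(methyl)amino]-1-oxopropan-2-yl]carbamate | CC(C)(C)OC(=O)N[C@H](C)C(=O)N(C)OC | starting material
2 | tert-butyl N-[(2R)-4-chloro-3-oxobutan-2-yl]carbamate | CC(C)(C)OC(=O)N[C@H](C)C(=O)CCl | intermediate
3 | tert-butyl N-[(2R,3R)-4-chloro-3-hydroxybutan-2-yl]carbamate | CC(C)(C)OC(=O)N[C@H](C)[C@@H](O)CCl | intermediate (not isolated)
4 | tert-butyl N-[(1R)-1-[(2R)-oxiran-2-yl]ethyl]carbamate | CC(C)(C)OC(=O)N[C@H](C)[C@@H]1CO1 | intermediate
5 | cyclohexa-1,4-diene | C1=CCC=CC1 | starting material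
6 | cyclohexa-2,5-dien-1-yllithium | [Li]C1C=CCC=C1 | intermediate (not isolated)
7 | tert-butyl N-[(2R,3S)-4-(cyclohexa-2,5-dien-1-yl)-3-hydroxybutan-2-yl]carbamate | CC(C)(C)OC(=O)N[C@H](C)[C@@H](O)CC1C=CCC=C1 | intermediate
8 | tert-butyl N-[(2R,3S)-3-(benzyloxy)-4-(cyclohexa-2,5-dien-1-yl)butan-2-yl]carbamate | CC(C)(C)OC(=O)N[C@H](C)[C@@H](OCc1ccccc1)CC1C=CCC=C1 | intermediate
9 | (2R,3S)-3-(benzyloxy)-4-(cyclohexa-2,5-dien-1-yl)butan-2-amine | N[C@H](C)[C@@H](OCc1ccccc1)CC1C=CCC=C1 | intermediate
10 | [(2R,3S,4aR,8aR)-3-(benzyloxy)-2-methyl-1,2,3,4,4a,7,8,8a-octahydroquinolin-8-yl]mercury trifluoroacetate (Hg on C8 trans to N1) | c1ccccc1CO[C@H]1C[C@@H]2C=CC[C@@H]([Hg]OC(=O)C(F)(F)F)[C@@H]2N[C@@H]1C | intermediate (not isolated)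
11 | (2R,3S,4aR,8aS)-3-(benzyloxy)-2-methyl-1,2,3,4,4a,7,8,8a-octahydroquinoline | c1ccccc1CO[C@H]1C[C@@H]2C=CCC[C@@H]2N[C@@H]1C | intermediate
12 | iodoacetyl chloride | O=C(Cl)CI | starting material
13 | 1-[(2R,3S,4aR,8aS)-3-(benzyloxy)-2-methyl-3,4,4a,7,8,8a-hexahydroquinolin-1(2H)-yl]-2-iodoethan-1-one | c1ccccc1CO[C@H]1C[C@@H]2C=CCC[C@@H]2N(C(=O)CI)[C@@H]1C | intermediate
14 | (2R,3S,4aR,5S,8aS)-3-(benzyloxy)-2-methyloctahydro-1,5-ethanoquinolin-10-one (lactam bridging N1 and C5 through C2'(=O)–C1') | c1ccccc1CO[C@H]1C[C@@H]2[C@H]3CCC[C@@H]2N(C(=O)C3)[C@@H]1C | intermediate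
15 | 2-[(2R,3S,4aR,5S,8aS)-3-(benzyloxy)-2-methyldecahydroquinolin-5-yl]ethan-1-ol | c1ccccc1CO[C@H]1C[C@@H]2[C@H](CCO)CCC[C@@H]2N[C@@H]1C | intermediate
16 | tert-butyl (2R,3S,4aR,5S,8aS)-3-(benzyloxy)-5-(2-hydroxyethyl)-2-methyloctahydroquinoline-1(2H)-carboxylate | c1ccccc1CO[C@H]1C[C@@H]2[C@H](CCO)CCC[C@@H]2N(C(=O)OC(C)(C)C)[C@@H]1C | intermediate
17 | tert-butyl (2R,3S,4aR,5S,8aS)-3-(benzyloxy)-2-methyl-5-(2-oxoethyl)octahydroquinoline-1(2H)-carboxylate | c1ccccc1CO[C@H]1C[C@@H]2[C@H](CC=O)CCC[C@@H]2N(C(=O)OC(C)(C)C)[C@@H]1C | intermediate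
18 | (R)-1,2-epoxypentane | CCC[C@@H]1CO1 | starting material
19 | [(3R)-3-hydroxyhexyl]triphenylphosphonium bromide | CCC[C@@H](O)CC[P+](c1ccccc1)(c1ccccc1)c1ccccc1.[Br-] | intermediate
20 | lithium (3R)-1-(triphenyl-λ5-phosphanylidene)hexan-3-olate (γ-oxido ylide) | CCC[C@@H]([O-])CC=P(c1ccccc1)(c1ccccc1)c1ccccc1.[Li+] | intermediate (not isolated)
21 | tert-butyl (2R,3S,4aR,5S,8aS)-3-(benzyloxy)-5-[(5R)-5-hydroxyoct-2-en-1-yl]-2-methyloctahydroquinoline-1(2H)-carboxylate (E/Z mixture) | c1ccccc1CO[C@H]1C[C@@H]2[C@H](CC=CC[C@H](O)CCC)CCC[C@@H]2N(C(=O)OC(C)(C)C)[C@@H]1C | intermediate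
22 | tert-butyl (2R,3S,4aR,5S,8aS)-3-(benzyloxy)-5-[(5R)-5-[(tert-butyldimethylsilyl)oxy]oct-2-en-1-yl]-2-methyloctahydroquinoline-1(2H)-carboxylate (E/Z mixture) | c1ccccc1CO[C@H]1C[C@@H]2[C@H](CC=CC[C@H](O[Si](C)(C)C(C)(C)C)CCC)CCC[C@@H]2N(C(=O)OC(C)(C)C)[C@@H]1C | intermediate
23 | tert-butyl (2R,3S,4aR,5R,8aS)-5-[(5R)-5-[(tert-butyldimethylsilyl)oxy]octyl]-3-hydroxy-2-methyloctahydroquinoline-1(2H)-carboxylate | O[C@H]1C[C@@H]2[C@H](CCCC[C@H](O[Si](C)(C)C(C)(C)C)CCC)CCC[C@@H]2N(C(=O)OC(C)(C)C)[C@@H]1C | intermediate
24 | (2E)-oct-2-enoic acid | CCCCC/C=C/C(=O)O | starting material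
25 | (2E)-oct-2-enoic 2,4,6-trichlorobenzoic anhydride | CCCCC/C=C/C(=O)OC(=O)c1c(Cl)cc(Cl)cc1Cl | intermediate (not isolated)
26 | tert-butyl (2R,3S,4aR,5R,8aS)-5-[(5R)-5-[(tert-butyldimethylsilyl)oxy]octyl]-2-methyl-3-{[(2E)-oct-2-enoyl]oxy}octahydroquinoline-1(2H)-carboxylate | CCCCC/C=C/C(=O)O[C@H]1C[C@@H]2[C@H](CCCC[C@H](O[Si](C)(C)C(C)(C)C)CCC)CCC[C@@H]2N(C(=O)OC(C)(C)C)[C@@H]1C | intermediate
27 | (2R,3S,4aR,5R,8aS)-5-[(5R)-5-hydroxyoctyl]-2-methyldecahydroquinolin-3-yl (2E)-oct-2-enoate | CCCCC/C=C/C(=O)O[C@H]1C[C@@H]2[C@H](CCCC[C@H](O)CCC)CCC[C@@H]2N[C@@H]1C | target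

## Step count and risks

Total step count: 17. Longest linear sequence: 16 steps (steps 1–11 and 13–17, from 1); step 12 is the side branch from 18.

**Step 8 (key step).** Hydrogen transfer to the carbamoylmethyl radical may outrun the 6-exo closure. The closure needs the amide rotamer with CH2 over ring B and the ring conformer with N1 axial, and allylic strain from the N-acyl group works against that conformer; the outcome would be simple loss of iodine without ring formation. The fallback sets out from amine 11 and uses a more electrophilic, longer-lived radical. Acylation with trichloroacetyl chloride and Et3N gives 1-[(2R,3S,4aR,8aS)-3-(benzyloxy)-2-methyl-3,4,4a,7,8,8a-hexahydroquinolin-1(2H)-yl]-2,2,2-trichloroethan-1-one F1. With Bu3SnH (3.5 equiv) and AIBN in refluxing benzene, the dichloro(carbamoyl)methyl radical closes 6-exo to the 1',1'-dichloro analogue of the lactam F2. The excess tin hydride then removes both chlorines in the same flask, and the route is rejoined at lactam 14.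

**Step 6.** The free amine may bind the divalent mercury salt and slow the addition, the benzyl ether oxygen may compete in a 5-exo closure, and the C8a–N bond may be lost again by β-elimination during hydride demercuration. The fallback sets out from carbamate 8 (step 5 is postponed) and uses the carbamate N–H as the nucleophile. Hg(OAc)2 in THF under kinetic conditions gives the N-Boc C8 acetoxymercurial F3, whose β-amido mercurial is reduced by NaBH4 without reversal to tert-butyl (2R,3S,4aR,8aS)-3-(benzyloxy)-2-methyl-3,4,4a,7,8,8a-hexahydroquinoline-1(2H)-carboxylate F4. Cold trifluoroacetic acid then gives amine 11.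

**Step 9.** Hydride addition to the hindered, bridged lactam may be slow, or the tetrahedral intermediate may collapse with C–O in place of C–N cleavage, which would give the tricyclic tertiary amine. The fallback sets out from lactam 14 and opens it by hydrolysis of an activated form. O-Methylation with Me3OBF4 gives the lactim ether tetrafluoroborate F5. Mild aqueous hydrolysis cleaves its C–N bond to methyl 2-[(2R,3S,4aR,5S,8aS)-3-(benzyloxy)-2-methyldecahydroquinolin-5-yl]acetate F6, which is trapped at once with Boc2O as tert-butyl (2R,3S,4aR,5S,8aS)-3-(benzyloxy)-5-(2-methoxy-2-oxoethyl)-2-methyloctahydroquinoline-1(2H)-carboxylate F7. Reduction with iBu2AlH at −78 °C gives aldehyde 17 directly, so steps 10 and 11 are bypassed.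

**Step 3.** The carbamate N–H consumes organolithium, the pentadienyl anion may attack through a terminal carbon (giving the conjugated diene isomer), and the lithiated epoxy carbamate may rearrange. The fallback forms C3–C4 in place of C4–C4a and sets out from amide 1. Commercial cyclohexa-2,5-diene-1-carboxylic acid is reduced with LiAlH4 to (cyclohexa-2,5-dien-1-yl)methanol F8 and converted with CBr4 and PPh3 into 3-(bromomethyl)cyclohexa-1,4-diene F9. Magnesium in THF gives (cyclohexa-2,5-dien-1-yl)methylmagnesium bromide F10. Addition of F10 to amide 1 (N–H first deprotonated with iPrMgCl) gives tert-butyl N-[(2R)-4-(cyclohexa-2,5-dien-1-yl)-3-oxobutan-2-yl]carbamate F11. The anti-selective reduction of step 2 (LiAlH(OtBu)3, EtOH, −78 °C) then gives alcohol 7.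

**Step 13.** The dilithiated γ-oxido ylide is aggregated and basic, so enolisation of aldehyde 17 may compete with olefination and conversion may be low. The fallback sets out from aldehyde 17 and epoxide 18 and replaces the Wittig coupling by olefin cross-metathesis. Methylenation of 17 with Ph3P=CH2 gives tert-butyl (2R,3S,4aR,5S,8aS)-3-(benzyloxy)-2-methyl-5-(prop-2-en-1-yl)octahydroquinoline-1(2H)-carboxylate F12. Epoxide 18 with vinylmagnesium bromide and catalytic CuI gives (4R)-hept-1-en-4-ol F13, which is silylated (TBSCl, imidazole) to tert-butyldimethyl{[(4R)-hept-1-en-4-yl]oxy}silane F14. Cross-metathesis of F12 with excess F14 (second-generation Grubbs catalyst, CH2Cl2, 40 °C) gives silyl ether 22, and step 14 is no longer needed.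

## Further compounds

F1 | step 8 | 1-[(2R,3S,4aR,8aS)-3-(benzyloxy)-2-methyl-3,4,4a,7,8,8a-hexahydroquinolin-1(2H)-yl]-2,2,2-trichloroethan-1-one | c1ccccc1CO[C@H]1C[C@@H]2C=CCC[C@@H]2N(C(=O)C(Cl)(Cl)Cl)[C@@H]1C
F2 | step 8 | 1',1'-dichloro analogue of lactam 14 (both chlorines on the carbon between C5 and the lactam carbonyl) | c1ccccc1CO[C@H]1C[C@@H]2[C@H]3CCC[C@@H]2N(C(=O)C3(Cl)Cl)[C@@H]1C
F3 | step 6 | tert-butyl (2R,3S,4aR,8aR)-8-(acetoxymercurio)-3-(benzyloxy)-2-methyl-3,4,4a,7,8,8a-hexahydroquinoline-1(2H)-carboxylate (Hg on C8 trans to N1) | c1ccccc1CO[C@H]1C[C@@H]2C=CC[C@@H]([Hg]OC(C)=O)[C@@H]2N(C(=O)OC(C)(C)C)[C@@H]1C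
F4 | step 6 | tert-butyl (2R,3S,4aR,8aS)-3-(benzyloxy)-2-methyl-3,4,4a,7,8,8a-hexahydroquinoline-1(2H)-carboxylate | c1ccccc1CO[C@H]1C[C@@H]2C=CCC[C@@H]2N(C(=O)OC(C)(C)C)[C@@H]1C
F5 | step 9 | O-methyl lactim ether tetrafluoroborate of lactam 14 (N1=C2'(OCH3) iminium ether) | c1ccccc1CO[C@H]1C[C@@H]2[C@H]3CCC[C@@H]2[N+](=C(OC)C3)[C@@H]1C.F[B-](F)(F)F
F6 | step 9 | methyl 2-[(2R,3S,4aR,5S,8aS)-3-(benzyloxy)-2-methyldecahydroquinolin-5-yl]acetate | c1ccccc1CO[C@H]1C[C@@H]2[C@H](CC(=O)OC)CCC[C@@H]2N[C@@H]1C
F7 | step 9 | tert-butyl (2R,3S,4aR,5S,8aS)-3-(benzyloxy)-5-(2-methoxy-2-oxoethyl)-2-methyloctahydroquinoline-1(2H)-carboxylate | c1ccccc1CO[C@H]1C[C@@H]2[C@H](CC(=O)OC)CCC[C@@H]2N(C(=O)OC(C)(C)C)[C@@H]1C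
F8 | step 3 | (cyclohexa-2,5-dien-1-yl)methanol | OCC1C=CCC=C1
F9 | step 3 | 3-(bromomethyl)cyclohexa-1,4-diene | BrCC1C=CCC=C1
F10 | step 3 | (cyclohexa-2,5-dien-1-yl)methylmagnesium bromide | Br[Mg]CC1C=CCC=C1
F11 | step 3 | tert-butyl N-[(2R)-4-(cyclohexa-2,5-dien-1-yl)-3-oxobutan-2-yl]carbamate | CC(C)(C)OC(=O)N[C@H](C)C(=O)CC1C=CCC=C1
F12 | step 13 | tert-butyl (2R,3S,4aR,5S,8aS)-3-(benzyloxy)-2-methyl-5-(prop-2-en-1-yl)octahydroquinoline-1(2H)-carboxylate | c1ccccc1CO[C@H]1C[C@@H]2[C@H](CC=C)CCC[C@@H]2N(C(=O)OC(C)(C)C)[C@@H]1C
F13 | step 13 | (4R)-hept-1-en-4-ol | CCC[C@@H](O)CC=C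
F14 | step 13 | tert-butyldimethyl{[(4R)-hept-1-en-4-yl]oxy}silane | CCC[C@@H](O[Si](C)(C)C(C)(C)C)CC=C
A1 | alternative 1 | benzyl N-[(1E)-buta-1,3-dien-1-yl]-N-[(2R,3S,5Z,11R)-3-(benzyloxy)-11-[(tert-butyldimethylsilyl)oxy]tetradec-5-en-2-yl]carbamate | C=C/C=C/N(C(=O)OCc1ccccc1)[C@H](C)[C@@H](OCc1ccccc1)C/C=C\CCCC[C@H](O[Si](C)(C)C(C)(C)C)CCC
A2 | alternative 1 | benzyl 3-(benzyloxy)-5-[(5R)-5-[(tert-butyldimethylsilyl)oxy]octyl]-2-methyl-cis-3,4,4a,5,6,8a-hexahydroquinoline-1(2H)-carboxylate (ring configuration as in 27) | c1ccccc1CO[C@H]1C[C@@H]2[C@H](CCCC[C@H](O[Si](C)(C)C(C)(C)C)CCC)CC=C[C@@H]2N(C(=O)OCc2ccccc2)[C@@H]1C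
A3 | alternative 2 | tert-butyl N-[(2R)-but-3-en-2-yl]-N-(cis-bicyclo[4.2.0]oct-7-en-2-yl)carbamate (N cis to the cyclobutene carbons) | C=C[C@@H](C)N(C(=O)OC(C)(C)C)[C@H]1CCC[C@H]2C=C[C@H]21
A4 | alternative 2 | tert-butyl 5-ethenyl-2-methyl-cis-4a,5,6,7,8,8a-hexahydroquinoline-1(2H)-carboxylate (ring configuration as in 27) | C1=C[C@@H]2[C@H](C=C)CCC[C@@H]2N(C(=O)OC(C)(C)C)[C@@H]1C
A5 | alternative 3 | levoglucosenone, (1S,5R)-6,8-dioxabicyclo[3.2.1]oct-2-en-4-one | O=C1C=C[C@H]2CO[C@@H]1O2
A6 | alternative 3 | tert-butyl{[(3E,9R)-dodeca-1,3-dien-9-yl]oxy}dimethylsilane | C=C/C=C/CCCC[C@H](O[Si](C)(C)C(C)(C)C)CCC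
A7 | alternative 3 | endo cis-fused cyclohexene adduct of levoglucosenone carrying the 5-silyloxyoctyl chain | O=C1[C@@H]3[C@H](CCCC[C@H](O[Si](C)(C)C(C)(C)C)CCC)C=CC[C@@H]3[C@H]2CO[C@@H]1O2
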